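Labels: ring A is the brominated ring (A-C1 OMe, A-C2 H, A-C3 Me, A-C4 Br, A-C5 OH, A-C6 carrying the ketone carbon). Ring B is the prenylated ring (B-C1 on the ketone carbon, B-C2 CHO, B-C3 OH, B-C4 H, B-C5 OH, B-C6 prenyl).
Feature used: A-C6 stands between a free hydroxyl (A-C5) and a methyl ether (A-C1), with the methyl group at A-C3 meta to both oxygens. A vinylketene and a 1-methoxyalkyne assemble this 2-substituted 3-methoxy-5-methylphenol pattern in one operation.
End game, read backwards: MOM removal; double Swern oxidation of a diol (ketone carbon and B-C2 CH2OH); A-C4 bromine by hydroxyl-directed ortho-bromination of the annulation phenol.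
Key disconnection: cutting A-C5/A-C6 and A-C1/A-C2 gives 3-methylcyclobut-2-enone (A-C2 to A-C5 plus the methyl group) and a methoxyalkyne (A-C1, A-C6). The propargylic carbon of the alkyne, the later ketone carbon, is already bonded to B-C1.
Ring B is bought as methyl 3,5-dihydroxybenzoate and dressed through a phthalide (formylation, reduction-lactonisation, bromination, Stille prenylation), whose lactol takes up lithium methoxyacetylide. Ring order: B (bought), auxiliary lactone ring (opened again), ring A last.

Key step: step 11

Remark (assumption): every intermediate with the lactol or carbinol carbon is racemic. This carbon becomes the ketone carbon in step 15, and the target has no stereocentre.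
Remark (design): ring B is not built by two successive amide-directed lithiations. An ortho-prenyl group offers a benzylic and allylic CH2 that strong base would remove before a ring hydrogen. A 2,6-disubstituted diethylbenzamide also cannot be unmasked beside MOM ethers. The phthalide route avoids both problems and fixes the two benzylic carbons at different oxidation levels.

Step 1
Reactants: 1 propyne; 2 trichloroacetyl chloride
Product: 4 4,4-dichloro-3-methylcyclobut-2-en-1-one, via dichloroketene 3 (not isolated)
Conditions: Zn(Cu), Et2O–DME, 0 °C → rt, dry-ice condenser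
Reagents that add atoms: none
Why: Zinc strips two chlorines from 2 to release dichloroketene, and the ketene–alkyne (2+2) cycloaddition joins its carbonyl carbon to the terminal, more nucleophilic alkyne carbon, which puts the methyl group on C3 next to the CCl2 carbon.

Step 2
Reactants: 4 4,4-dichloro-3-methylcyclobut-2-en-1-one
Product: 5 3-methylcyclobut-2-en-1-one
Conditions: Zn dust, AcOH, TMEDA, EtOH, 0 °C → rt; careful distillation (volatile), stored as a toluene solution
Reagents that add atoms: none
Why: Reductive dehalogenation of the α,α-dichloroketone by zinc runs through zinc enolates that acetic acid protonates, and the TMEDA buffer keeps the strained enone from acid-induced isomerisation or ring cleavage.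

Step 3
Reactants: 6 methyl 3,5-dihydroxybenzoate
Product: 8 methyl 2-formyl-3,5-dihydroxybenzoate, via aryl iminium chloride 7 (not isolated)
Conditions: POCl3, DMF, MeCN, 0 °C → rt; then H2O, 50 °C
Reagents that add atoms: N,N-dimethylformamide, CN(C)C=O; water, O
Why: Vilsmeier–Haack formylation attacks the carbon that is ortho to one hydroxyl and para to the other (C2, equivalent to C6) rather than the crowded C4 between the two hydroxyls, as is usual for resorcinols, and water hydrolyses iminium salt 7 to the aldehyde.

Step 4
Reactants: 8 methyl 2-formyl-3,5-dihydroxybenzoate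
Product: 9 methyl 2-formyl-3,5-bis(methoxymethoxy)benzoate
Conditions: MOMCl (3 equiv), i-Pr2NEt, Bu4NI (cat.), CH2Cl2, 0 → 40 °C
Reagents that add atoms: chloromethyl methyl ether, COCCl
Why: O-Alkylation with the highly reactive chloromethyl ether caps both phenols as acetals, with excess reagent and gentle heating used to overcome the hydrogen bond of the C3 hydroxyl to the aldehyde.

Step 5
Reactants: 9 methyl 2-formyl-3,5-bis(methoxymethoxy)benzoate
Product: 11 4,6-bis(methoxymethoxy)isobenzofuran-1(3H)-one, via hydroxy ester 10 (not isolated)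
Conditions: NaBH4, MeOH, 0 °C → rt
Reagents that add atoms: none
Why: Chemoselective borohydride reduction of the aldehyde gives the benzylic alkoxide of 10, which lactonises at once onto the neighbouring methyl ester (transesterification to a five-membered ring).

Step 6
Reactants: 11 4,6-bis(methoxymethoxy)isobenzofuran-1(3H)-one
Product: 12 7-bromo-4,6-bis(methoxymethoxy)isobenzofuran-1(3H)-one
Conditions: NBS (1.05 equiv), MeCN, 0 °C → rt, dark
Reagents that add atoms: N-bromosuccinimide, O=C1CCC(=O)N1Br
Why: Electrophilic aromatic bromination goes to C7, which is ortho to the C6 acetal oxygen and para to the C4 one, in preference to C5, which is squeezed between both OMOM groups, in line with the behaviour of 3,5-dialkoxybenzoates.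

Step 7
Reactants: 12 7-bromo-4,6-bis(methoxymethoxy)isobenzofuran-1(3H)-one; 13 tributyl(3-methylbut-2-en-1-yl)stannane
Product: 14 4,6-bis(methoxymethoxy)-7-(3-methylbut-2-en-1-yl)isobenzofuran-1(3H)-one
Conditions: Pd(PPh3)4 (5 mol %), toluene, 110 °C, degassed
Reagents that add atoms: none
Why: In this Migita–Kosugi–Stille coupling, zerovalent palladium inserts into the C–Br bond that the ortho lactone carbonyl activates, and reductive elimination from the allylpalladium intermediate takes place at the unsubstituted allyl terminus to give the linear prenyl arene.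

Step 8
Reactants: 14 4,6-bis(methoxymethoxy)-7-(3-methylbut-2-en-1-yl)isobenzofuran-1(3H)-one
Product: 15 (±)-4,6-bis(methoxymethoxy)-7-(3-methylbut-2-en-1-yl)-1,3-dihydroisobenzofuran-1-ol
Conditions: i-Bu2AlH (1.1 equiv), CH2Cl2, −78 °C; aq. potassium sodium tartrate
Reagents that add atoms: none
Why: Partial reduction of a lactone with one equivalent of i-Bu2AlH at low temperature stops at the aluminium hemiacetal, which gives the racemic lactol on work-up, while MOM ethers and the alkene are inert.

Step 9
Reactants: 15 (±)-lactol; 16 2-chloro-1,1-dimethoxyethane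
Product: 19 (±)-1-[2-(hydroxymethyl)-3,5-bis(methoxymethoxy)-6-(3-methylbut-2-en-1-yl)phenyl]-3-methoxyprop-2-yn-1-ol, via lithium methoxyacetylide 17 (not isolated), via ring-opened aldehyde alkoxide 18 (not isolated)
Conditions: 16 (3 equiv), LiNEt2 (9 equiv, from Et2NH and n-BuLi), THF, −78 → 0 °C; then 15, −78 → 0 °C; H2O quench; no contact with acid
Reagents that add atoms: none
Why: Threefold action of LiNEt2 on 16 (loss of MeOH, loss of HCl, deprotonation) gives lithium methoxyacetylide, one equivalent of which opens the lactol to aldehyde alkoxide 18 while a second adds to the carbonyl group (1,2-addition of an alkynyllithium, slim enough for a 2,6-disubstituted benzaldehyde), so the new carbinol centre forms racemic.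

Step 10
Reactants: 19 (±)-diol
Product: 20 (±)-bis-TBS ether of 19 (1-methoxyalkyne carrying ring B on its propargylic OTBS carbon; B-C2 CH2OTBS; B-C3 and B-C5 OMOM; B-C6 prenyl)
Conditions: TBSCl (3 equiv), imidazole, DMAP (cat.), DMF, rt; chromatography on Et3N-deactivated silica
Reagents that add atoms: tert-butyldimethylsilyl chloride, CC(C)(C)[Si](C)(C)Cl
Why: Imidazole-promoted silylation under nearly neutral conditions protects both hydroxyls without exposing the propargylic alcohol of the ynol ether to the protonation that would start a Meyer–Schuster-type rearrangement.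

Step 11
Reactants: 20 (±)-1-methoxyalkyne; 5 3-methylcyclobut-2-en-1-one
Product: 25 (±)-2-{(tert-butyldimethylsilyloxy)[2-(tert-butyldimethylsilyloxymethyl)-3,5-bis(methoxymethoxy)-6-(3-methylbut-2-en-1-yl)phenyl]methyl}-3-methoxy-5-methylphenol, via isopropenylketene 21 (not isolated), via alkenylcyclobutenone adduct 22 (not isolated), via dienylketene 23 (not isolated), via cyclohexadienone 24 (not isolated)
Conditions: 5 (2 equiv, in two portions), toluene (0.5 M), base-washed sealed tube, 80 °C, then 110 °C
Reagents that add atoms: none
Why: At 80 °C enone 5 opens by a conrotatory four-electron electrocyclic reaction to vinylketene 21, whose ketene C=C bond adds (2+2) to ynol ether 20 to give 4-alkenylcyclobutenone 22; further heating opens 22 in the same way to dienylketene 23, which closes to dienone 24 and tautomerises to phenol 25. The closest known reaction type is the Danheiser benzannulation of cyclobutenones with 1-alkoxyalkynes, applied here to a more heavily substituted alkyne. Ring A is closed by a disrotatory six-electron electrocyclisation that joins A-C4 to A-C5, after the (2+2) event has made the two new skeletal bonds A-C5 to A-C6 and A-C1 to A-C2. No lasting stereocentre arises, because the sp3 ring carbon of 22 ends as planar A-C2 and the racemic carbinol carbon is a spectator that step 15 oxidises. Only one orientation of the (2+2) step is wanted, and oxygen lone-pair donation polarises the triple bond so that the carbon bearing the carbinol substituent is the electron-rich terminus and attacks the electrophilic central ketene carbon, which places that substituent at A-C6 flanked by the new hydroxyl (A-C5) and the methyl ether (A-C1). Chemoselectivity rests on the ynol ether being a far better ketene partner than the prenyl alkene; the neutral medium leaves silyl and MOM ethers alone, and a methyl ynol ether has no β-hydrogen, so thermal fragmentation to a ketene is closed off.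

Step 12
Reactants: 25 (±)-phenol
Product: 26 (±)-6-bromo derivative of 25 (bromine at A-C4)
Conditions: NBS (1.0 equiv), i-Pr2NH (0.1 equiv), CH2Cl2, −78 → 0 °C, dark
Reagents that add atoms: N-bromosuccinimide, O=C1CCC(=O)N1Br
Why: In this amine-mediated ortho-bromination of a phenol, NBS and i-Pr2NH form N-bromodiisopropylamine, which the phenol holds by a hydrogen bond and which hands bromine to the only free ortho carbon A-C4 (also para to the methoxy group) faster than A-C2, ring B or the prenyl alkene can react at low temperature.

Step 13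
Reactants: 26 (±)-bromophenol
Product: 27 (±)-MOM ether of 26 (A-C5 OMOM)
Conditions: MOMCl, i-Pr2NEt, Bu4NI (cat.), CH2Cl2, 0 → 40 °C
Reagents that add atoms: chloromethyl methyl ether, COCCl
Why: O-Alkylation with MOMCl masks the phenol so that neither o-quinone methide formation under fluoride nor attack of activated DMSO on the phenol can interfere later, and the amine base avoids a free phenoxide next to the benzhydrylic silyl ether.

Step 14
Reactants: 27 (±)-tris-MOM bis-TBS ether
Product: 28 (±)-[3-bromo-6-methoxy-2-(methoxymethoxy)-4-methylphenyl][2-(hydroxymethyl)-3,5-bis(methoxymethoxy)-6-(3-methylbut-2-en-1-yl)phenyl]methanol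
Conditions: Bu4NF (3 equiv), THF, 0 °C → rt
Reagents that add atoms: none
Why: Fluoride-induced desilylation, driven by the strong Si–F bond, frees both alcohols while aryl bromide, MOM acetals and alkene are untouched.

Step 15
Reactants: 28 (±)-diol
Product: 30 2-[3-bromo-6-methoxy-2-(methoxymethoxy)-4-methylbenzoyl]-4,6-bis(methoxymethoxy)-3-(3-methylbut-2-en-1-yl)benzaldehyde, via bis(alkoxysulfonium) dichloride 29 (not isolated)
Conditions: (COCl)2 (5 equiv), DMSO (10 equiv), CH2Cl2, −78 → −60 °C; then Et3N, −78 → 0 °C
Reagents that add atoms: none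
Why: Swern oxidation with excess reagent turns both hydroxyls into alkoxysulfonium ions (29) before any base is present, so that Et3N releases ketone and aldehyde together and the hydroxy aldehyde, lactol, lactone drain typical of 1,2-benzenedimethanols is avoided.

Step 16
Reactants: 30 tris-MOM keto aldehyde
Product: 31 Pestalone B, 2-(3-bromo-2-hydroxy-6-methoxy-4-methylbenzoyl)-4,6-dihydroxy-3-(3-methylbut-2-en-1-yl)benzaldehyde
Conditions: 3 M aq. HCl, THF–i-PrOH, rt → 40 °C
Reagents that add atoms: none
Why: Acid-catalysed acetal hydrolysis removes the three aryl MOM groups, two of them helped by the neighbouring carbonyl groups, under dilute-acid conditions of the kind that spare ortho-prenylphenols from chroman formation, and it avoids base, which could trigger an intramolecular Cannizzaro–Tishchenko shift of the keto aldehyde.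

Compound list
1 | propyne | CC#C | starting material
2 | trichloroacetyl chloride | ClC(Cl)(Cl)C(=O)Cl | starting material
3 | dichloroketene | ClC(Cl)=C=O | intermediate
4 | 4,4-dichloro-3-methylcyclobut-2-en-1-one | CC1=CC(=O)C1(Cl)Cl | intermediate
5 | 3-methylcyclobut-2-en-1-one | CC1=CC(=O)C1 | intermediate
6 | methyl 3,5-dihydroxybenzoate | COC(=O)c1cc(O)cc(O)c1 | starting material
7 | N-[2,4-dihydroxy-6-(methoxycarbonyl)benzylidene]-N-methylmethanaminium chloride | COC(=O)c1cc(O)cc(O)c1C=[N+](C)C.[Cl-] | intermediate
8 | methyl 2-formyl-3,5-dihydroxybenzoate | COC(=O)c1cc(O)cc(O)c1C=O | intermediate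
9 | methyl 2-formyl-3,5-bis(methoxymethoxy)benzoate | COC(=O)c1cc(OCOC)cc(OCOC)c1C=O | intermediate
10 | methyl 2-(hydroxymethyl)-3,5-bis(methoxymethoxy)benzoate | COC(=O)c1cc(OCOC)cc(OCOC)c1CO | intermediate
11 | 4,6-bis(methoxymethoxy)isobenzofuran-1(3H)-one | O=C1OCc2c(OCOC)cc(OCOC)cc12 | intermediate
12 | 7-bromo-4,6-bis(methoxymethoxy)isobenzofuran-1(3H)-one | O=C1OCc2c(OCOC)cc(OCOC)c(Br)c12 | intermediate
13 | tributyl(3-methylbut-2-en-1-yl)stannane | CCCC[Sn](CCCC)(CCCC)CC=C(C)C | starting material
14 | 4,6-bis(methoxymethoxy)-7-(3-methylbut-2-en-1-yl)isobenzofuran-1(3H)-one | O=C1OCc2c(OCOC)cc(OCOC)c(CC=C(C)C)c12 | intermediate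
15 | (±)-4,6-bis(methoxymethoxy)-7-(3-methylbut-2-en-1-yl)-1,3-dihydroisobenzofuran-1-ol | OC1OCc2c(OCOC)cc(OCOC)c(CC=C(C)C)c12 | intermediate
16 | 2-chloro-1,1-dimethoxyethane | COC(CCl)OC | starting material
17 | lithium methoxyacetylide | [Li]C#COC | intermediate
18 | lithium alkoxide of 2-(hydroxymethyl)-3,5-bis(methoxymethoxy)-6-(3-methylbut-2-en-1-yl)benzaldehyde | [Li]OCc1c(OCOC)cc(OCOC)c(CC=C(C)C)c1C=O | intermediate
19 | (±)-1-[2-(hydroxymethyl)-3,5-bis(methoxymethoxy)-6-(3-methylbut-2-en-1-yl)phenyl]-3-methoxyprop-2-yn-1-ol | COC#CC(O)c1c(CO)c(OCOC)cc(OCOC)c1CC=C(C)C | intermediate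
20 | (±)-bis-TBS ether of 19, the 1-methoxyalkyne for the key step | COC#CC(O[Si](C)(C)C(C)(C)C)c1c(CO[Si](C)(C)C(C)(C)C)c(OCOC)cc(OCOC)c1CC=C(C)C | intermediate
21 | 3-methylbuta-1,3-dien-1-one (isopropenylketene) | C=C(C)C=C=O | intermediate
22 | 4-isopropenyl-3-methoxycyclobut-2-en-1-one carrying the ring B carbinol TBS ether at C2 (racemic, mixture of diastereomers) | COC1=C(C(=O)C1C(C)=C)C(O[Si](C)(C)C(C)(C)C)c1c(CO[Si](C)(C)C(C)(C)C)c(OCOC)cc(OCOC)c1CC=C(C)C | intermediate
23 | (±)-dienylketene, 3-methoxy-5-methylhexa-1,3,5-trien-1-one carrying the ring B carbinol TBS ether at C2, ketene and isopropenyl groups cis on the central double bond | O=C=C(C(O[Si](C)(C)C(C)(C)C)c1c(CO[Si](C)(C)C(C)(C)C)c(OCOC)cc(OCOC)c1CC=C(C)C)/C(OC)=C\C(C)=C | intermediate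
24 | (±)-3-methoxy-5-methylcyclohexa-2,4-dien-1-one carrying the ring B carbinol TBS ether at C2 | COC1=C(C(=O)CC(C)=C1)C(O[Si](C)(C)C(C)(C)C)c1c(CO[Si](C)(C)C(C)(C)C)c(OCOC)cc(OCOC)c1CC=C(C)C | intermediate
25 | (±)-diaryl carbinol TBS ether with complete ring A (2-hydroxy-6-methoxy-4-methylphenyl) and protected ring B | COc1cc(C)cc(O)c1C(O[Si](C)(C)C(C)(C)C)c1c(CO[Si](C)(C)C(C)(C)C)c(OCOC)cc(OCOC)c1CC=C(C)C | intermediate
26 | (±)-bromophenol, 25 with Br at A-C4 | COc1cc(C)c(Br)c(O)c1C(O[Si](C)(C)C(C)(C)C)c1c(CO[Si](C)(C)C(C)(C)C)c(OCOC)cc(OCOC)c1CC=C(C)C | intermediate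
27 | (±)-MOM ether of 26 | COc1cc(C)c(Br)c(OCOC)c1C(O[Si](C)(C)C(C)(C)C)c1c(CO[Si](C)(C)C(C)(C)C)c(OCOC)cc(OCOC)c1CC=C(C)C | intermediate
28 | (±)-diol, benzhydrol with B-C2 CH2OH | COc1cc(C)c(Br)c(OCOC)c1C(O)c1c(CO)c(OCOC)cc(OCOC)c1CC=C(C)C | intermediate
29 | (±)-bis(dimethylalkoxysulfonium) dichloride of 28 | COc1cc(C)c(Br)c(OCOC)c1C(O[S+](C)C)c1c(CO[S+](C)C)c(OCOC)cc(OCOC)c1CC=C(C)C.[Cl-].[Cl-] | intermediate
30 | 2-[3-bromo-6-methoxy-2-(methoxymethoxy)-4-methylbenzoyl]-4,6-bis(methoxymethoxy)-3-(3-methylbut-2-en-1-yl)benzaldehyde | COc1cc(C)c(Br)c(OCOC)c1C(=O)c1c(C=O)c(OCOC)cc(OCOC)c1CC=C(C)C | intermediate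
31 | Pestalone B | COc1cc(C)c(Br)c(O)c1C(=O)c1c(C=O)c(O)cc(O)c1CC=C(C)C | target

Total step count: 16.
Longest linear sequence: 14 steps (6 to 31, steps 3 to 16). Steps 1 and 2 form the short second branch.

Steps most likely to fail

Step 11. Crowding around the propargylic carbon may slow the (2+2) union so much that the vinylketene is lost by dimerisation or by acylating phenol already formed. The long heating needed to keep opening 5 may also wear down the ynol ether. The fallback sets out from 20 and comes back at 25, and it makes the ketene by light instead of heat.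
- 3-Methylbut-3-en-2-one is trifluoroacetylated (LiN(SiMe3)2, CF3CO2CH2CF3, THF, −78 °C) to 1,1,1-trifluoro-5-methylhex-5-ene-2,4-dione F1.
- Detrifluoroacetylative diazo transfer (MsN3, Et3N, H2O, MeCN) then gives 1-diazo-3-methylbut-3-en-2-one F2.
- Irradiation of F2 together with 20 (300 nm, ClCH2CH2Cl, rt) triggers a photochemical Wolff rearrangement to the same vinylketene 21 at ambient temperature. There 20 is not stressed and adduct 22 can build up.
- A short separate thermolysis (80 to 110 °C) takes 22 through 23 and 24 to 25.

This is the diazo ketone version of the benzannulation. It uses another ketene precursor and another mode of activation, and it uncouples cycloaddition from aromatisation.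

Step 12. Electrophilic bromine may be consumed by the trisubstituted prenyl alkene, with participation of the neighbouring B-C5 acetal oxygen, before the phenol ring is fully brominated. The fallback sets out from 12 and comes back at 26, and it carries a much less nucleophilic alkene through the bromination.
- Allyltributylstannane under the conditions of step 7 should give 7-allyl-4,6-bis(methoxymethoxy)isobenzofuran-1(3H)-one F3.
- The operations of steps 8 to 12 are repeated in the allyl series. They lead through the allyl lactol F4, the allyl diol F5, the allyl bis-TBS methoxyalkyne F6 and the allyl annulation phenol F7 to the allyl bromophenol F8.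
- Cross-metathesis of F8 with excess 2-methylbut-2-ene (second-generation Grubbs catalyst, CH2Cl2, 40 °C) then turns the allyl group into the prenyl group and delivers 26.

Step 15. Activation of the benzhydrol, which is flanked by four ortho substituents, may be incomplete, so that the primary alcohol is oxidised alone. The free secondary hydroxyl would then close on the new aldehyde to a lactol that is oxidised on to a lactone. The fallback sets out from 28 and comes back at 30, and it oxidises the two carbons one after the other, ketone first.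
- Selective silylation of the unhindered primary hydroxyl (TBSCl 1.05 equiv, imidazole, CH2Cl2, 0 °C) gives the primary mono-TBS ether F9.
- Dess–Martin periodinane (NaHCO3, CH2Cl2) oxidises the remaining benzhydrol to the silyloxymethyl benzophenone F10.
- Bu4NF buffered with AcOH frees the hydroxymethyl benzophenone F11, whose tertiary hemiketal form cannot be oxidised.
- A second Dess–Martin or MnO2 oxidation of the open form gives 30.

Further compounds
F1 | step 11 | 1,1,1-trifluoro-5-methylhex-5-ene-2,4-dione | CC(=C)C(=O)CC(=O)C(F)(F)F
F2 | step 11 | 1-diazo-3-methylbut-3-en-2-one | CC(=C)C(=O)C=[N+]=[N-]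
F3 | step 12 | 7-allyl-4,6-bis(methoxymethoxy)isobenzofuran-1(3H)-one | O=C1OCc2c(OCOC)cc(OCOC)c(CC=C)c12
F4 | step 12 | allyl lactol, (±)-7-allyl-4,6-bis(methoxymethoxy)-1,3-dihydroisobenzofuran-1-ol | OC1OCc2c(OCOC)cc(OCOC)c(CC=C)c12
F5 | step 12 | allyl diol, (±)-1-[6-allyl-2-(hydroxymethyl)-3,5-bis(methoxymethoxy)phenyl]-3-methoxyprop-2-yn-1-ol | COC#CC(O)c1c(CO)c(OCOC)cc(OCOC)c1CC=C
F6 | step 12 | allyl bis-TBS methoxyalkyne (racemic) | COC#CC(O[Si](C)(C)C(C)(C)C)c1c(CO[Si](C)(C)C(C)(C)C)c(OCOC)cc(OCOC)c1CC=C
F7 | step 12 | allyl annulation phenol (racemic) | COc1cc(C)cc(O)c1C(O[Si](C)(C)C(C)(C)C)c1c(CO[Si](C)(C)C(C)(C)C)c(OCOC)cc(OCOC)c1CC=C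
F8 | step 12 | allyl bromophenol (racemic) | COc1cc(C)c(Br)c(O)c1C(O[Si](C)(C)C(C)(C)C)c1c(CO[Si](C)(C)C(C)(C)C)c(OCOC)cc(OCOC)c1CC=C
F9 | step 15 | primary mono-TBS ether of 28 (racemic) | COc1cc(C)c(Br)c(OCOC)c1C(O)c1c(CO[Si](C)(C)C(C)(C)C)c(OCOC)cc(OCOC)c1CC=C(C)C
F10 | step 15 | silyloxymethyl benzophenone | COc1cc(C)c(Br)c(OCOC)c1C(=O)c1c(CO[Si](C)(C)C(C)(C)C)c(OCOC)cc(OCOC)c1CC=C(C)C
F11 | step 15 | hydroxymethyl benzophenone | COc1cc(C)c(Br)c(OCOC)c1C(=O)c1c(CO)c(OCOC)cc(OCOC)c1CC=C(C)C
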